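## Analysis of the target

Compound 26 is a germacrane: one ten-membered carbocycle (C1–C10) with no second carbocycle to fix its shape, an isopropenyl group on C7, methyl groups on C4 and C10, and oxygen on seven ring carbons. Two trisubstituted epoxides span C1–C10 and C4–C5. In both, the two ring bonds leaving the oxirane are cis, so both derive from ring-cis (Z) trisubstituted olefins. The eight stereocentres are (1R,3S,4S,5S,7R,8S,9S,10S). On a flat drawing the C3 ester oxygen, the isopropenyl group, the C8 ester oxygen, the C9 hydroxyl and the 1,10-epoxide oxygen share one face and only the 4,5-epoxide oxygen lies on the other. The 1,10-epoxide is therefore cis to its neighbouring carbinol (C9) and the 4,5-epoxide trans to its neighbour (C3). Sensitive groups are the angelate (isomerises to the tiglate under base, nucleophiles or heat), the two tertiary epoxides (acid, transannular attack by the C9 hydroxyl), the vicinal ester/alcohol pair at C8/C9 (acyl migration) and the isopropenyl group (competes in electrophilic epoxidation). The hard parts are the medium ring, the contiguous triad C7–C8–C9 on a flexible ring, and three secondary oxygens that must end as two different esters and one free hydroxyl. The strategy rests on the carbon run C9–C10(CH3)=C1–C2–C3–C4(CH3)=C5–C6 that underlies the two epoxides: it is the eight-membered ring of commercial diene 1, whose allylic CH2 groups next to the methyl-bearing carbons are exactly C3 and C9, and the two missing ring carbons C7 and C8 are those of a vinyl group.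

## Retrosynthetic reasoning

**26 ⇒ 25.** The oxirane oxygen on C1–C10 is removed first. In 25 the neighbouring C9 hydroxyl can deliver that oxygen in a metal-alkoxide-directed epoxidation, which picks this olefin out of four C=C bonds and sets the cis relation to C9. It also means the free C9 hydroxyl next to the C8 ester exists for only two steps.

**25 ⇒ 24.** The C9–H bond is cut to give ketone 24. Keeping C9 as a carbonyl until here provides the handle for C7 and C8, keeps C1=C10 electron-poor, and avoids having to tell two neighbouring hydroxyls apart, because the C8 oxygen is acylated before C9 becomes a carbinol. The forward reduction must add hydride so that the C9 oxygen ends cis to the C8 ester.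

**24 ⇒ 22 + 23, and 22 ⇒ 20.** The C8–O bond is taken apart in two stages. An electrophilic oxygen source should approach enolate 21 from the ring periphery, which places the oxygen trans to the isopropenyl group, whereas 26 has it cis. Esterification with acid 23 is therefore planned with inversion, so one step forms the ester and corrects C8. Behind 22, the C8–O bond is cut to ketone 20, whose only kinetically acidic position is C8.

**20 ⇒ 17 + 18, and 17 ⇒ 16.** The angelate is attached where the molecule has a single hydroxyl and no base-labile stereocentre. It is not carried through steps 9–11, where an ester on C3 could be lost by vinylogous β-elimination or isomerised. It is not put on later, when an α-acyloxy ketone at C8 or a second free hydroxyl at C9 would be present. Hence silyl ether 16 as the form in which C3 passes the basic steps.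

**16 ⇒ 14 + 15, and 14 ⇒ 13 ⇒ 12.** The C7–C11 bond is cut to dienone 14 and boronate 15. Once C7=C8 is in place, C7 is the β-carbon of the C9 ketone, and a catalyst-controlled conjugate addition can set it; the second enone (C1=C10) is α-methylated and β-substituted and should not react. The unsaturation is traced through silyl enol ether 13 to ketone 12.

**12 ⇒ 11 ⇒ 10.** The silyl group and then the 4,5-oxirane oxygen are removed. The epoxide is installed directly after ring expansion because in 10 the C4=C5 bond is the only electron-rich olefin (C1=C10 is an enone and the isopropenyl group is not yet present). The free C3 hydroxyl can guide a peracid to the face that gives the trans relation.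

**10 ⇒ 7 (key disconnection).** The C6–C7 bond is cut and C6–C9 re-formed, contracting the ten-membered ring to the eight-membered vinyl carbinol 7. In the forward direction the C9 oxyanion drives the shift of allylic C6 across the vinyl group. This makes the medium ring by enlargement of an existing ring rather than by end-to-end closure and delivers the C9 carbonyl needed later. Both Z olefins, both methyl groups and the C3 stereocentre are already present.

**7 ⇒ 5 + 6.** The C9–C8 bond is cut: addition of vinyl reagent 6 to the ketone of 5 brings in C7 and C8. The new carbinol configuration does not matter because that carbon becomes the carbonyl.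

**5 ⇒ 4 ⇒ 3 ⇒ 2 ⇒ 1.** The hydroxy enone comes from mono-oxidation of the twofold-symmetric diol 4, whose hydroxyls are equivalent. Diol 4 comes from enantioselective twofold reduction of dione 3, which fixes C3 of the target. Dione 3 comes from twofold allylic oxidation of diene 1 at the CH2 groups next to the methyl-bearing carbons.

## Alternatives that were turned down

**Alternative 1:** The ring is cut at C9–C10. Forward, a chromium-mediated, nickel-catalysed Nozaki–Hiyama–Kishi reaction adds a Z-alkenyl iodide at C10 to a C9 aldehyde in an open-chain precursor and gives A1, (1(10)Z,4Z)-3-silyloxy-8-(4-methoxybenzyloxy)germacra-1(10),4,11-trien-9-ol.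
- For: C3, C7, C8 and both Z olefins are built on an open chain, where acyclic stereocontrol is more dependable than anything done on the ring. The coupling tolerates the functionality and closes ten-membered carbocycles. A1 carries three differently masked oxygens that map directly onto the two esters and the hydroxyl. On reliability of C7/C8 and on oxygen differentiation it is stronger than the chosen route.
- Against: the precursor needs two separately constructed Z-trisubstituted olefins and three stereocentres before the ring exists. Closure is a high-dilution medium-ring cyclisation with a large excess of a toxic metal salt. The sense of 1,2-induction at C9 (chelated or Felkin-type) is uncertain in a ring-forming transition state. The benzyl-type ether at C8 must later be exchanged for a senecioate beside a free C9 hydroxyl.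
- In place of those strengths the chosen strategy offers a six-step entry to the ring from a commodity diene, with both olefins bought and no cyclisation.

**Alternative 2:** The ring is cut at C3–C4 with C4–C5 as an alkyne. Forward, an alkynylchromium from an iodoalkyne adds to a C3 aldehyde and closes the cycloalkynol A2, the 8,9-acetonide of 15-norgermacra-1(10)Z,11-dien-4-yne-3,8,9-triol. A syn-carbometalation must then add the C4 methyl and create the ring-cis C4=C5 bond.
- For: no Z olefin has to be made at C4=C5 in the chain. Syn addition across a ring alkyne can only give the ring-cis alkene. The cis-acetonide acts as a turn element. On convergence it is at least as good as the chosen route.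
- Against: the closure must build a strained cyclodecyne. The C3 carbinol forms with little control from remote centres. A regio-defined syn methylmetalation of an unactivated ring alkyne is the least secure operation and follows the key step. The acetonide finally releases two neighbouring hydroxyls that must be told apart.
- The chosen route has one high-risk step instead of two, and the methyl groups and olefin geometry are present from the start.

**Alternative 3:** The transannular bond C3–C8 is added retrosynthetically, giving a bicyclic ring-fusion diol built on a chiral-pool terpenoid cyclohexenone. Forward, oxidative glycol cleavage releases A3, (1(10)Z,4Z)-9-(4-methoxybenzyloxy)germacra-1(10),4,11-triene-3,8-dione.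
- For: C7 comes with its isopropenyl group from the chiral pool, which is stronger than the catalytic C7 step of the chosen route. The six-membered rings enforce both Z olefins. The ten-membered ring arises by bond cleavage without dilution, equal to the chosen route on that point.
- Against: A3 has a β,γ-unsaturated C3 ketone prone to conjugation, and a C8 ketone flanked by epimerisable C7 and by C9–H, which is both α to the carbonyl and allylic. Two ring ketones must each be reduced under conformational control. The annulated diol with its C9 oxygen costs several steps.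
- In place of the chiral-pool C7, the chosen route sets C3 before the ring exists by a reagent-controlled reduction, and its key-step product 10 has one ketone and no isomerisable β,γ-enone.

Key step: step 6

## Remarks before the steps (assumptions on the chemistry)

- Ten-membered-ring compounds carry germacrane numbering (ring C1–C10, isopropenyl C11–C13 on C7, C14 on C10, C15 on C4). Cis and trans refer to the ring drawn flat.
- Commercial 1 contains some 1,6-dimethyl isomer; it is assumed that the isomeric oxidation product is removed at dione 3 by crystallisation or chromatography.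
- The configuration at C1 of 7 and the C8=C9 geometry of 9, 13 and 21 do not reach the target. Compounds 7 and 13 are drawn as the expected isomers, 9 and 21 without defined C8=C9 geometry.
- The C4 descriptor is R with a free C3 hydroxyl and S with a silylated or acylated one; the configuration is the same.
- (S,S)-Ph-bod* is (1S,4S)-2,5-diphenylbicyclo[2.2.2]octa-2,5-diene.

## Steps

Step 1
Reactants: 1 (1Z,5Z)-1,5-dimethylcycloocta-1,5-diene
Product: 2 (2Z,6Z)-2,6-dimethylcycloocta-2,6-diene-1,5-diol (mixture of racemic and meso diastereomers)
Conditions: SeO2 (0.5 equiv), t-BuOOH (5 equiv), CH2Cl2, 25 °C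
Reagents that add atoms: tert-butyl hydroperoxide CC(C)(C)OO (terminal oxygen source; selenium dioxide O=[Se]=O is the carrier)
Why: Riley-type allylic oxidation: the ene reaction/[2,3]-shift sequence oxidises the allylic CH2 on the more substituted olefin carbon and returns the double bond to its place, so each C(CH3)=CH unit is hydroxylated at the ring CH2 next to the methyl-bearing carbon and both cis olefins are kept. The carbinol configurations are removed in step 2.

Step 2
Reactants: 2 (2Z,6Z)-2,6-dimethylcycloocta-2,6-diene-1,5-diol
Product: 3 (2Z,6Z)-2,6-dimethylcycloocta-2,6-diene-1,5-dione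
Conditions: MnO2 (excess), CH2Cl2, 25 °C
Reagents that add atoms: none
Why: Activated MnO2 oxidises allylic alcohols under neutral heterogeneous conditions, so both diastereomers of 2 converge on achiral 3 without base that could move the olefins into the doubly activated CH2 positions.

Step 3
Reactants: 3 (2Z,6Z)-2,6-dimethylcycloocta-2,6-diene-1,5-dione
Product: 4 (1S,5S,2Z,6Z)-2,6-dimethylcycloocta-2,6-diene-1,5-diol
Conditions: (R)-2-methyl-CBS-oxazaborolidine (0.4 equiv), catecholborane (3 equiv), toluene, −78 °C; then MeOH, H2O
Reagents that add atoms: none
Why: Corey–Bakshi–Shibata reduction: each carbonyl is flanked by a methyl-substituted alkenyl carbon (large) and a CH2 (small), and on the usual model the (R)-catalyst should give the (S)-carbinol; catecholborane at low temperature avoids hydroboration. Because two identical carbonyls are reduced, most wrong-face reduction ends in the separable meso diol, which should raise the enantiomeric purity of 4.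

Step 4
Reactants: 4 (1S,5S,2Z,6Z)-2,6-dimethylcycloocta-2,6-diene-1,5-diol
Product: 5 (5S,2Z,6Z)-5-hydroxy-2,6-dimethylcycloocta-2,6-dien-1-one
Conditions: MnO2 (limited charge, monitored), CH2Cl2, 0 °C
Reagents that add atoms: none
Why: Allylic oxidation of one of two equivalent hydroxyls of the twofold-symmetric diol, so no regiochemical question arises; over-oxidised 3 and unreacted 4 are recycled. Reversible transannular hemiketal formation in the product is expected to slow the second oxidation.

Step 5
Reactants: 5 (5S,2Z,6Z)-5-hydroxy-2,6-dimethylcycloocta-2,6-dien-1-one; 6 vinylmagnesium bromide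
Product: 7 (1R,5S,2Z,6Z)-1-ethenyl-2,6-dimethylcycloocta-2,6-diene-1,5-diol
Conditions: CeCl3, 6 (3.5 equiv), THF, −78 → 0 °C; then aq NH4Cl
Reagents that add atoms: vinylmagnesium bromide (6) C=C[Mg]Br
Why: Organocerium-mediated 1,2-addition to a hindered, enolisable enone; the first equivalent deprotonates the hydroxyl. Addition anti to the transannular metal alkoxide bridge should give the cis diol drawn, but this centre becomes the carbonyl carbon in step 6, so either epimer is usable.

Step 6
Reactants: 7 (1R,5S,2Z,6Z)-1-ethenyl-2,6-dimethylcycloocta-2,6-diene-1,5-diol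
Product: 10 (3S,1(10)Z,4Z)-3-hydroxy-4,10-dimethylcyclodeca-1(10),4-dien-9-one, via dipotassium dialkoxide 8 (not isolated), via dipotassium enolate alkoxide 9 (not isolated)
Conditions: KH (3 equiv), 18-crown-6 (3 equiv), THF, 0 → 25 °C; then AcOH
Reagents that add atoms: none
Why: In dialkoxide 8 the tertiary C9 oxyanion weakens the C9–C6 bond (allylic to C4=C5), and C6 moves across the vinyl group to its terminus C7, either as a concerted [1,3] shift or by heterolysis to a tethered allyl anion/divinyl ketone pair that recombines by 1,4-addition; this gives the cross-conjugated C8=C9 enolate 9, protonated at C8 on quench. The closest known reaction type is the alkoxide-accelerated [1,3]-sigmatropic two-carbon ring expansion of potassium 1-vinylcycloalk-3-en-1-olates of medium rings. The ten-membered ring is not closed end to end: the eight-membered ring is enlarged by insertion of C8 and C7 between C9 and C6, so no high dilution is needed. No stereocentre is created; C9 becomes the carbonyl carbon and C3 is a spectator. The step needs [1,3] rather than [3,3] selectivity: the [3,3] mode would have to bond the methyl-bearing terminus C4 through a chair or boat array that the ring-cis C4=C5 bond of an eight-membered ring cannot reach, whereas C6 and C7 are both unsubstituted. It also needs C6 to bond to C7 and not to C1 of the ring enone (which would contract the ring to a cyclohexene); C1 is the β-carbon of an α-methylated, β-substituted enone and far less electrophilic than the vinyl terminus. Both ring-cis olefins should survive because the allyl fragment stays tethered through C3–C2 and is short-lived, and the C3 oxygen, kept as an alkoxide, cannot be expelled from the allyl anion as an ether or ester would be.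

Step 7
Reactants: 10 (3S,1(10)Z,4Z)-3-hydroxy-4,10-dimethylcyclodeca-1(10),4-dien-9-one
Product: 11 (3S,4R,5S,1(10)Z)-4,5-epoxy-3-hydroxy-4,10-dimethylcyclodec-1(10)-en-9-one
Conditions: mCPBA (1.1 equiv), CH2Cl2/aq phosphate buffer (pH 7), 0 °C
Reagents that add atoms: 3-chloroperbenzoic acid OOC(=O)c1cccc(Cl)c1
Why: Hydroxyl-directed peracid epoxidation: with H3 in the plane of C4=C5 (allylic strain with C6) the hydroxyl lies on the open peripheral face and C2 blocks the other, the arrangement that makes peracid epoxidation of medium-ring (Z)-cycloalk-2-en-1-ols trans selective; this sets C4 and C5 with the oxirane trans to the C3 oxygen. The only other olefin, C1=C10, is conjugated to the ketone and too electron-poor to compete.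

Step 8
Reactants: 11 (3S,4R,5S,1(10)Z)-4,5-epoxy-3-hydroxy-4,10-dimethylcyclodec-1(10)-en-9-one
Product: 12 (3S,4S,5S,1(10)Z)-4,5-epoxy-4,10-dimethyl-3-(triethylsilyloxy)cyclodec-1(10)-en-9-one
Conditions: Et3SiCl, imidazole, DMF, 0 °C
Reagents that add atoms: chlorotriethylsilane CC[Si](Cl)(CC)CC
Why: Standard silylation; the ether keeps the C3 oxygen a poor leaving group through the basic steps 9–11, where an ester at C3 could be lost by vinylogous β-elimination.

Step 9
Reactants: 12 (3S,4S,5S,1(10)Z)-4,5-epoxy-4,10-dimethyl-3-(triethylsilyloxy)cyclodec-1(10)-en-9-one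
Product: 13 (3S,4S,5S,1(10)Z)-4,5-epoxy-4,10-dimethyl-3-(triethylsilyloxy)-9-(trimethylsilyloxy)cyclodeca-1(10),8-diene
Conditions: LiN(iPr)2, Me3SiCl (in situ), THF, −78 °C
Reagents that add atoms: chlorotrimethylsilane C[Si](C)(C)Cl
Why: Kinetic deprotonation of the enone at the α′ carbon C8 (the only sp3 α position) with in situ silylation gives the cross-conjugated silyl enol ether; its C8=C9 geometry is of no consequence.

Step 10
Reactants: 13 (3S,4S,5S,1(10)Z)-4,5-epoxy-4,10-dimethyl-3-(triethylsilyloxy)-9-(trimethylsilyloxy)cyclodeca-1(10),8-diene
Product: 14 (3S,4S,5S,1(10)Z,7Z)-4,5-epoxy-4,10-dimethyl-3-(triethylsilyloxy)cyclodeca-1(10),7-dien-9-one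
Conditions: Pd(OAc)2 (1.1 equiv), MeCN, 25 °C
Reagents that add atoms: none
Why: Saegusa–Ito oxidation: the C8-bound palladium enolate undergoes syn β-hydride elimination of H7. The ring-cis (7Z) enone is expected, because the C6–C7–C8–C9 unit is gauche in the ring and cis is the stable geometry of a disubstituted olefin in a ten-membered ring.

Step 11
Reactants: 14 (3S,4S,5S,1(10)Z,7Z)-4,5-epoxy-4,10-dimethyl-3-(triethylsilyloxy)cyclodeca-1(10),7-dien-9-one; 15 isopropenylboronic acid pinacol ester
Product: 16 (3S,4S,5S,7S,1(10)Z)-4,5-epoxy-3-(triethylsilyloxy)germacra-1(10),11-dien-9-one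
Conditions: [RhCl(C2H4)2]2 (3 mol%), (S,S)-Ph-bod* (7 mol%), 15 (2 equiv), KOH (0.2 equiv), dioxane/H2O 10:1, 40 °C
Reagents that add atoms: isopropenylboronic acid pinacol ester (15) CC(=C)B1OC(C)(C)C(C)(C)O1
Why: Hayashi–Miyaura conjugate addition with a chiral diene ligand: the alkenylrhodium adds only to the unhindered disubstituted enone C7=C8, since α-methylated, β-substituted C1=C10 is not a substrate for this catalyst. C7 is set by the catalyst; the ligand antipode is the one that converts cyclohex-2-enone into (S)-3-substituted cyclohexanones (taken to be S,S), which for this ring-cis enone corresponds to (7S).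

Step 12
Reactants: 16 (3S,4S,5S,7S,1(10)Z)-4,5-epoxy-3-(triethylsilyloxy)germacra-1(10),11-dien-9-one
Product: 17 (3S,4R,5S,7S,1(10)Z)-4,5-epoxy-3-hydroxygermacra-1(10),11-dien-9-one
Conditions: Bu4NF, AcOH (1:1), THF, 0 °C
Reagents that add atoms: none
Why: Buffered fluoride cleaves the triethylsilyl ether without exposing the epoxide to acid or the epoxy alkoxide to base (no Payne rearrangement).

Step 13
Reactants: 17 (3S,4R,5S,7S,1(10)Z)-4,5-epoxy-3-hydroxygermacra-1(10),11-dien-9-one; 18 angelic acid
Product: 20 (3S,4S,5S,7S,1(10)Z)-3-angeloyloxy-4,5-epoxygermacra-1(10),11-dien-9-one, via mixed anhydride 19 (not isolated)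
Conditions: 18, 2,4,6-Cl3C6H2COCl, Et3N, toluene, 25 °C; then 17, 75 °C
Reagents that add atoms: angelic acid (18) C/C=C(/C)C(=O)O
Why: Yamaguchi esterification through mixed anhydride 19, run without a nucleophilic catalyst, is the established way to acylate hindered secondary alcohols with angelic acid without Z-to-E isomerisation. It is placed here because 17 has a single hydroxyl and no base-labile stereocentre (C7 is β to the ketone).

Step 14
Reactants: 20 (3S,4S,5S,7S,1(10)Z)-3-angeloyloxy-4,5-epoxygermacra-1(10),11-dien-9-one
Product: 22 (3S,4S,5S,7R,8R,1(10)Z)-3-angeloyloxy-4,5-epoxy-8-hydroxygermacra-1(10),11-dien-9-one, via potassium enolate 21 (not isolated)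
Conditions: KN(SiMe3)2, THF, −78 °C; 2-(phenylsulfonyl)-3-phenyloxaziridine, −78 °C; then AcOH
Reagents that add atoms: 2-(phenylsulfonyl)-3-phenyloxaziridine O=S(=O)(c1ccccc1)N1OC1c1ccccc1
Why: Kinetic α′-deprotonation at C8 and oxidation of enolate 21 by the N-sulfonyloxaziridine. With H7 in the enolate plane the C6–C7 ring bond shields one face, so the reagent should enter from the ring periphery, which puts the new oxygen trans to the isopropenyl group (8R); the angelate has no acidic α-hydrogen and is untouched at −78 °C.

Step 15
Reactants: 22 (3S,4S,5S,7R,8R,1(10)Z)-3-angeloyloxy-4,5-epoxy-8-hydroxygermacra-1(10),11-dien-9-one; 23 senecioic acid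
Product: 24 (3S,4S,5S,7R,8S,1(10)Z)-3-angeloyloxy-4,5-epoxy-8-senecioyloxygermacra-1(10),11-dien-9-one
Conditions: 23, PPh3, DIAD, toluene, 0 → 25 °C
Reagents that add atoms: senecioic acid (23) CC(C)=CC(=O)O
Why: Mitsunobu esterification: the alkoxyphosphonium ion is displaced by senecioate with inversion, a displacement the adjacent carbonyl accelerates, so the ester oxygen ends cis to the isopropenyl group (8S) as in the target. Triphenylphosphine is too weak a Michael donor towards the α,β-disubstituted angelate to isomerise it under these conditions.

Step 16
Reactants: 24 (3S,4S,5S,7R,8S,1(10)Z)-3-angeloyloxy-4,5-epoxy-8-senecioyloxygermacra-1(10),11-dien-9-one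
Product: 25 (3S,4S,5S,7R,8S,9R,1(10)Z)-3-angeloyloxy-4,5-epoxy-8-senecioyloxygermacra-1(10),11-dien-9-ol
Conditions: NaBH4, CeCl3·7H2O, MeOH, −78 °C
Reagents that add atoms: none
Why: Luche reduction gives 1,2-reduction of the enone. With the C8–O bond eclipsing the carbonyl (the usual arrangement of α-acyloxy ketones, reinforced by cerium) C7 lies on one face of C9=O and only H8 on the other, so hydride should enter past H8 from the periphery and give the 8,9-cis hydroxy ester (9R); the low temperature suppresses acyl migration.

Step 17
Reactants: 25 (3S,4S,5S,7R,8S,9R,1(10)Z)-3-angeloyloxy-4,5-epoxy-8-senecioyloxygermacra-1(10),11-dien-9-ol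
Product: 26 (1R,3S,4S,5S,7R,8S,9S,10S)-3-angeloyloxy-1,10:4,5-diepoxy-8-senecioyloxygermacr-11-en-9-ol (CNP0320216.1)
Conditions: VO(acac)2 (5 mol%), t-BuOOH (1.5 equiv, decane), CH2Cl2, 0 °C
Reagents that add atoms: tert-butyl hydroperoxide CC(C)(C)OO
Why: Vanadium-catalysed hydroxyl-directed epoxidation: only the allylic-alcohol olefin C1=C10 should react, since the isopropenyl group is bishomoallylic and the ester olefins are electron-poor. Delivery from the vanadate ester with a small O–C9–C10=C1 dihedral and C8 turned away from the C10 methyl gives, as with medium-ring (Z)-cycloalk-2-en-1-ols, the epoxide cis to the hydroxyl, i.e. (1R,10S).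

## Compound list

1 | (1Z,5Z)-1,5-dimethylcycloocta-1,5-diene | C/C1=C/CC/C(C)=C\CC1 | starting material
2 | (2Z,6Z)-2,6-dimethylcycloocta-2,6-diene-1,5-diol, mixture of racemic and meso forms (carbinol centres undefined) | OC1C/C=C(C)\C(O)C/C=C1/C | intermediate
3 | (2Z,6Z)-2,6-dimethylcycloocta-2,6-diene-1,5-dione | O=C1C/C=C(C)\C(=O)C/C=C1/C | intermediate
4 | (1S,5S,2Z,6Z)-2,6-dimethylcycloocta-2,6-diene-1,5-diol | O[C@H]1C/C=C(C)\[C@@H](O)C/C=C1/C | intermediate
5 | (5S,2Z,6Z)-5-hydroxy-2,6-dimethylcycloocta-2,6-dien-1-one | O=C1C/C=C(C)\[C@@H](O)C/C=C1/C | intermediate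
6 | vinylmagnesium bromide | C=C[Mg]Br | starting material
7 | (1R,5S,2Z,6Z)-1-ethenyl-2,6-dimethylcycloocta-2,6-diene-1,5-diol | C=C[C@]1(O)C/C=C(C)\[C@@H](O)C/C=C1/C | intermediate
8 | dipotassium 1,5-dialkoxide of 7 | C=C[C@]1([O-])C/C=C(C)\[C@@H]([O-])C/C=C1/C.[K+].[K+] | intermediate (not isolated)
9 | dipotassium salt of 10 (C3 alkoxide, C8=C9 enolate, enolate geometry undefined) | [O-]C1=CCC/C=C(C)\[C@@H]([O-])C/C=C1/C.[K+].[K+] | intermediate (not isolated)
10 | (3S,1(10)Z,4Z)-3-hydroxy-4,10-dimethylcyclodeca-1(10),4-dien-9-one | O=C1CCC/C=C(C)\[C@@H](O)C/C=C1/C | intermediate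
11 | (3S,4R,5S,1(10)Z)-4,5-epoxy-3-hydroxy-4,10-dimethylcyclodec-1(10)-en-9-one | O=C1CCC[C@@H]2O[C@]2(C)[C@@H](O)C/C=C1/C | intermediate
12 | (3S,4S,5S,1(10)Z)-4,5-epoxy-4,10-dimethyl-3-(triethylsilyloxy)cyclodec-1(10)-en-9-one | O=C1CCC[C@@H]2O[C@]2(C)[C@@H](O[Si](CC)(CC)CC)C/C=C1/C | intermediate
13 | (3S,4S,5S,1(10)Z)-4,5-epoxy-4,10-dimethyl-3-(triethylsilyloxy)-9-(trimethylsilyloxy)cyclodeca-1(10),8-diene (ring-cis C8=C9 drawn) | C[Si](C)(C)O/C1=C/CC[C@@H]2O[C@]2(C)[C@@H](O[Si](CC)(CC)CC)C/C=C1/C | intermediate
14 | (3S,4S,5S,1(10)Z,7Z)-4,5-epoxy-4,10-dimethyl-3-(triethylsilyloxy)cyclodeca-1(10),7-dien-9-one | O=C1/C=C\C[C@@H]2O[C@]2(C)[C@@H](O[Si](CC)(CC)CC)C/C=C1/C | intermediate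
15 | isopropenylboronic acid pinacol ester | CC(=C)B1OC(C)(C)C(C)(C)O1 | starting material
16 | (3S,4S,5S,7S,1(10)Z)-4,5-epoxy-3-(triethylsilyloxy)germacra-1(10),11-dien-9-one | C=C(C)[C@H]1C[C@@H]2O[C@]2(C)[C@@H](O[Si](CC)(CC)CC)C/C=C(C)\C(=O)C1 | intermediate
17 | (3S,4R,5S,7S,1(10)Z)-4,5-epoxy-3-hydroxygermacra-1(10),11-dien-9-one | C=C(C)[C@H]1C[C@@H]2O[C@]2(C)[C@@H](O)C/C=C(C)\C(=O)C1 | intermediate
18 | angelic acid, (Z)-2-methylbut-2-enoic acid | C/C=C(/C)C(=O)O | starting material
19 | angelic 2,4,6-trichlorobenzoic anhydride | C/C=C(/C)C(=O)OC(=O)c1c(Cl)cc(Cl)cc1Cl | intermediate (not isolated)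
20 | (3S,4S,5S,7S,1(10)Z)-3-angeloyloxy-4,5-epoxygermacra-1(10),11-dien-9-one | C=C(C)[C@H]1C[C@@H]2O[C@]2(C)[C@@H](OC(=O)/C(C)=C\C)C/C=C(C)\C(=O)C1 | intermediate
21 | potassium C8=C9 enolate of 20 (enolate geometry undefined) | C=C(C)[C@H]1C[C@@H]2O[C@]2(C)[C@@H](OC(=O)/C(C)=C\C)C/C=C(C)\C([O-])=C1.[K+] | intermediate (not isolated)
22 | (3S,4S,5S,7R,8R,1(10)Z)-3-angeloyloxy-4,5-epoxy-8-hydroxygermacra-1(10),11-dien-9-one | C=C(C)[C@H]1C[C@@H]2O[C@]2(C)[C@@H](OC(=O)/C(C)=C\C)C/C=C(C)\C(=O)[C@@H]1O | intermediate
23 | senecioic acid, 3-methylbut-2-enoic acid | CC(C)=CC(=O)O | starting material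
24 | (3S,4S,5S,7R,8S,1(10)Z)-3-angeloyloxy-4,5-epoxy-8-senecioyloxygermacra-1(10),11-dien-9-one | C=C(C)[C@H]1C[C@@H]2O[C@]2(C)[C@@H](OC(=O)/C(C)=C\C)C/C=C(C)\C(=O)[C@H]1OC(=O)C=C(C)C | intermediate
25 | (3S,4S,5S,7R,8S,9R,1(10)Z)-3-angeloyloxy-4,5-epoxy-8-senecioyloxygermacra-1(10),11-dien-9-ol | C=C(C)[C@H]1C[C@@H]2O[C@]2(C)[C@@H](OC(=O)/C(C)=C\C)C/C=C(C)\[C@@H](O)[C@H]1OC(=O)C=C(C)C | intermediate
26 | (1R,3S,4S,5S,7R,8S,9S,10S)-3-angeloyloxy-1,10:4,5-diepoxy-8-senecioyloxygermacr-11-en-9-ol | C=C(C)[C@H]1C[C@@H]2O[C@]2(C)[C@@H](OC(=O)/C(C)=C\C)C[C@H]2O[C@@]2(C)[C@@H](O)[C@H]1OC(=O)C=C(C)C | target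

## Step count and least certain steps

Total: 17 steps. Longest linear sequence: 17 steps from 1 (6, 15, 18 and 23 are purchased).

**Step 6 (key step).** The ring-opened allyl anion may recombine at the wrong carbon: C6 onto C1 of the ring enone (contraction to a cyclohexene) or C4 onto C7 (the [3,3] mode). It may also be protonated before it recombines, which leaves an open-chain divinyl ketone, and β-cleavage started by the C3 alkoxide is a further leak. All follow from the fully ionic pathway. Fallback, from 7 back to 10: both hydroxyls are silylated (chlorotrimethylsilane, imidazole) to the bis(trimethylsilyl) ether F1. Thermolysis at about 300 °C in a sealed tube or flow reactor effects the neutral siloxy-[1,3] shift by homolysis of the same C9–C6 bond and recombination at the unsubstituted termini, giving the bis-silylated enol ether F2. Methanolysis (K2CO3, MeOH) of both silyl groups returns 10. No carbanion is formed, so neither Michael-type bonding at C1 nor β-elimination of the C3 oxygen applies.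

**Step 11.** Transmetalation of the α-branched alkenyl pinacol boronate may be slow, with protodeboronation. Facial selectivity may be eroded or reversed, because the ligand sense is carried over from six-membered enones to a twisted ten-membered one, because step 10 may deliver some ring-trans enone, or because the ring has its own bias. The antipodal ligand is the first remedy for a reversed sense. Fallback, from 14 back to 16: stoichiometric diisopropenylcuprate (isopropenylmagnesium bromide, CuBr·SMe2) with chlorotrimethylsilane in THF at −78 °C gives the trimethylsilyl enol ether F3 of the adduct, and methanolysis (K2CO3, MeOH) gives 16. Control passes from the catalyst to the ring conformation (peripheral attack), and its sense is not known beforehand. The C7 epimers are diastereomers and would be separated at 16.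

**Step 14.** Facial selectivity at C8 may be lower than, or opposite to, the peripheral-attack model. Fallback, from 20 to 24: if the oxygen enters cis to the isopropenyl group, the same hydroxylation gives the (8S)-hydroxy ketone F4, which is esterified with retention (3-methylbut-2-enoyl chloride, pyridine, CH2Cl2, 0 °C) to 24. Either C8 epimer therefore reaches 24, one by inversion (step 15) and the other by retention.

**Step 15.** Backside displacement at a ring carbon next to tertiary C7 may be slow, leading to elimination towards C7 or to esterification with retention through an acyloxyphosphonium pathway. Fallback, from 22 to 24: the hydroxyl is converted at −78 °C (trifluoromethanesulfonic anhydride, pyridine) into the 8-triflate F5, which is displaced with inversion by caesium senecioate (23, Cs2CO3, 18-crown-6, toluene). The leaving group is then formed under non-nucleophilic conditions and the nucleophile is a free carboxylate.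

**Step 16.** Facial selectivity may be poor if the ring reacts through a conformer with C7 anti to C10 about C8–C9, which would give the 8,9-trans isomer; acyl migration from O8 to O9 may follow reduction. Fallback, from 24 to 25 with recycling: the (9S)-epimer F6 is re-oxidised at its allylic carbinol with MnO2 to 24. The reduction is then repeated under catalyst control with a 2-methyl-CBS-oxazaborolidine and catecholborane at −78 °C, using the (R)-catalyst if the methyl-substituted alkenyl arm acts as the large group.

## Further compounds

F1 | step 6 | (1R,5S,2Z,6Z)-1-ethenyl-2,6-dimethyl-1,5-bis(trimethylsilyloxy)cycloocta-2,6-diene | C=C[C@]1(O[Si](C)(C)C)C/C=C(C)\[C@@H](O[Si](C)(C)C)C/C=C1/C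
F2 | step 6 | (3S,1(10)Z,4Z)-4,10-dimethyl-3,9-bis(trimethylsilyloxy)cyclodeca-1(10),4,8-triene (C8=C9 geometry undefined) | C[Si](C)(C)OC1=CCC/C=C(C)\[C@@H](O[Si](C)(C)C)C/C=C1/C
F3 | step 11 | 9-O-trimethylsilyl enol ether (C8=C9) of 16 | C=C(C)[C@H]1C[C@@H]2O[C@]2(C)[C@@H](O[Si](CC)(CC)CC)C/C=C(C)\C(O[Si](C)(C)C)=C1
F4 | step 14 | (3S,4S,5S,7R,8S,1(10)Z)-3-angeloyloxy-4,5-epoxy-8-hydroxygermacra-1(10),11-dien-9-one (C8 epimer of 22) | C=C(C)[C@H]1C[C@@H]2O[C@]2(C)[C@@H](OC(=O)/C(C)=C\C)C/C=C(C)\C(=O)[C@H]1O
F5 | step 15 | 8-O-trifluoromethanesulfonate of 22 | C=C(C)[C@H]1C[C@@H]2O[C@]2(C)[C@@H](OC(=O)/C(C)=C\C)C/C=C(C)\C(=O)[C@@H]1OS(=O)(=O)C(F)(F)F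
F6 | step 16 | (3S,4S,5S,7R,8S,9S,1(10)Z)-3-angeloyloxy-4,5-epoxy-8-senecioyloxygermacra-1(10),11-dien-9-ol (C9 epimer of 25) | C=C(C)[C@H]1C[C@@H]2O[C@]2(C)[C@@H](OC(=O)/C(C)=C\C)C/C=C(C)\[C@H](O)[C@H]1OC(=O)C=C(C)C
A1 | alternative 1 | (1(10)Z,4Z)-3-(tert-butyldimethylsilyloxy)-8-(4-methoxybenzyloxy)germacra-1(10),4,11-trien-9-ol | C=C(C)[C@H]1C/C=C(C)\[C@@H](O[Si](C)(C)C(C)(C)C)C/C=C(C)\[C@@H](O)[C@H]1OCc2ccc(OC)cc2
A2 | alternative 2 | 15-norgermacra-1(10)Z,11-dien-4-yne-3,8,9-triol 8,9-acetonide | C=C(C)[C@H]1CC#C[C@@H](O)C/C=C(C)\[C@H]2OC(C)(C)O[C@H]21
A3 | alternative 3 | (1(10)Z,4Z)-9-(4-methoxybenzyloxy)germacra-1(10),4,11-triene-3,8-dione | C=C(C)[C@H]1C/C=C(C)\C(=O)C/C=C(C)\[C@@H](OCc2ccc(OC)cc2)C1=O
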